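**Retrosynthetic overview**
1. The target comes from the silyl-protected 8-hydroxy germacranolide 25: free the C8 hydroxyl, acylate it with methacryloyl chloride, then remove the two primary silyl ethers.
2. 25 comes from the open-chain enal / Morita–Baylis–Hillman alcohol 22 by a palladium-catalysed reductive allylation that forms C6–C7. The ten-membered carbocycle closes first and the γ-lactone closes onto it in the same flask.
3. 22 comes from a B-alkyl Suzuki–Miyaura coupling (C3–C4) of iodoenal 9 (fragment A) with alkene 20 (fragment B).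
4. Fragment A comes from propargyl alcohol and methyl chloroformate; a syn-stannylcupration fixes the C4=C5 geometry. Fragment B comes from (S)-5-(hydroxymethyl)butyrolactone (C8), a trans-selective allylation (C10) and a Morita–Baylis–Hillman reaction with methyl acrylate (C11–C13).

Assumption: the SMILES is read as the trans-fused 6,12-lactone (3aR,4S,6R,10Z,11aR); atoms are named by germacrane numbers (C6 lactone carbinol, C7 ring-fusion CH, C8 ester carbinol, C10 CH bearing C14H2OH, C4=C5 ring alkene with C15H2OH on C4, C11=C13 exocyclic methylene, C12 lactone carbonyl).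

**Fragment A**

Step 1
Reactants: 1 prop-2-yn-1-ol
Product: 2 tert-butyl(diphenyl)(prop-2-yn-1-yloxy)silane
Conditions: TBDPSCl, imidazole, DMF, 0 °C to r.t.
Reagents that add atoms: tert-butyl(chloro)diphenylsilane CC(C)(C)[Si](Cl)(c1ccccc1)c1ccccc1
Why: Standard silyl ether formation on an unhindered primary alcohol; no stereocentre.

Step 2
Reactants: 2 tert-butyl(diphenyl)(prop-2-yn-1-yloxy)silane + 3 methyl chloroformate
Product: 5 methyl 4-{[tert-butyl(diphenyl)silyl]oxy}but-2-ynoate, via lithium acetylide 4 (not isolated)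
Conditions: n-BuLi, THF, −78 °C; then ClCO2Me, −78 to 0 °C
Reagents that add atoms: none
Why: C-acylation of a lithium acetylide with a chloroformate gives the ynoate and brings in the future C6.

Step 3
Reactants: 5 methyl 4-{[tert-butyl(diphenyl)silyl]oxy}but-2-ynoate
Product: 6 methyl (2E)-4-{[tert-butyl(diphenyl)silyl]oxy}-3-(trimethylstannyl)but-2-enoate
Conditions: Li[Me3SnCu(SPh)] (2 equiv, from (Me3Sn)2, MeLi and CuSPh), MeOH (1.7 equiv), THF, −100 to −78 °C
Reagents that add atoms: hexamethyldistannane C[Sn](C)(C)[Sn](C)(C)C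
Why: Kinetic syn-stannylcupration of the ynoate with protonation in place puts tin on C4 trans to the ester, so the CH2OSi group (C15) ends up cis to the future C6 as the target requires.

Step 4
Reactants: 6 methyl (2E)-4-{[tert-butyl(diphenyl)silyl]oxy}-3-(trimethylstannyl)but-2-enoate
Product: 7 methyl (2E)-4-{[tert-butyl(diphenyl)silyl]oxy}-3-iodobut-2-enoate
Conditions: I2, CH2Cl2, 0 °C, dark
Reagents that add atoms: iodine II
Why: Iododestannylation of an alkenylstannane proceeds with retention of alkene geometry.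

Step 5
Reactants: 7 methyl (2E)-4-{[tert-butyl(diphenyl)silyl]oxy}-3-iodobut-2-enoate
Product: 8 (2E)-4-{[tert-butyl(diphenyl)silyl]oxy}-3-iodobut-2-en-1-ol
Conditions: i-Bu2AlH (2.2 equiv), CH2Cl2, −78 °C
Reagents that add atoms: none
Why: 1,2-Reduction of the enoate by the aluminium hydride leaves the vinyl iodide and the geometry untouched.

Step 6
Reactants: 8 (2E)-4-{[tert-butyl(diphenyl)silyl]oxy}-3-iodobut-2-en-1-ol
Product: 9 (2E)-4-{[tert-butyl(diphenyl)silyl]oxy}-3-iodobut-2-enal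
Conditions: MnO2 (15 equiv), CH2Cl2, r.t., dark
Reagents that add atoms: none
Why: Mild allylic oxidation gives the enal without acid or base that could isomerise the alkene; used at once.

**Fragment B**

Step 7
Reactants: 10 (5S)-5-(hydroxymethyl)oxolan-2-one
Product: 11 (5S)-5-{[(triethylsilyl)oxy]methyl}oxolan-2-one
Conditions: Et3SiCl, imidazole, CH2Cl2, 0 °C
Reagents that add atoms: chlorotriethylsilane CC[Si](Cl)(CC)CC
Why: Silyl ether formation; the chiral-pool stereocentre (future C8, S) is not touched.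

Step 8
Reactants: 11 (5S)-5-{[(triethylsilyl)oxy]methyl}oxolan-2-one + 12 allyl bromide
Product: 14 (3R,5S)-3-(prop-2-en-1-yl)-5-{[(triethylsilyl)oxy]methyl}oxolan-2-one, via lithium enolate 13 (not isolated)
Conditions: LiN(i-Pr)2 (1.1 equiv), THF, −78 °C; then allyl bromide, −78 to −40 °C
Reagents that add atoms: none
Why: Lactone enolate alkylation occurs on the face opposite the C5 silyloxymethyl group, giving the 3,5-trans lactone and setting C10 as R (minor cis isomer removed by chromatography).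

Step 9
Reactants: 14 (3R,5S)-3-(prop-2-en-1-yl)-5-{[(triethylsilyl)oxy]methyl}oxolan-2-one
Product: 15 (2S,4R)-4-(hydroxymethyl)-1-[(triethylsilyl)oxy]hept-6-en-2-ol
Conditions: LiBH4, THF, 0 °C to r.t.
Reagents that add atoms: none
Why: Borohydride reduction opens the lactone to the diol (C14 primary OH, C8 secondary OH) under conditions mild enough to avoid silyl migration.

Step 10
Reactants: 15 (2S,4R)-4-(hydroxymethyl)-1-[(triethylsilyl)oxy]hept-6-en-2-ol
Product: 17 (4R,6S)-6-{[tert-butyl(dimethyl)silyl]oxy}-4-({[tert-butyl(diphenyl)silyl]oxy}methyl)-7-[(triethylsilyl)oxy]hept-1-ene, via mono-TBDPS ether 16 (not isolated)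
Conditions: TBDPSCl (1.05 equiv), imidazole, CH2Cl2, −20 to 0 °C; then 2,6-lutidine, TBSOTf, −78 to −40 °C
Reagents that add atoms: tert-butyl(chloro)diphenylsilane CC(C)(C)[Si](Cl)(c1ccccc1)c1ccccc1; tert-butyldimethylsilyl trifluoromethanesulfonate CC(C)(C)[Si](C)(C)OS(=O)(=O)C(F)(F)F
Why: Sequential silyl ether formation: the bulky chloride takes only the primary C14 hydroxyl, and the triflate then caps the secondary C8 hydroxyl in the same flask.

Step 11
Reactants: 17 (4R,6S)-6-{[tert-butyl(dimethyl)silyl]oxy}-4-({[tert-butyl(diphenyl)silyl]oxy}methyl)-7-[(triethylsilyl)oxy]hept-1-ene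
Product: 18 (2S,4R)-2-{[tert-butyl(dimethyl)silyl]oxy}-4-({[tert-butyl(diphenyl)silyl]oxy}methyl)hept-6-enal
Conditions: (COCl)2 (4 equiv), DMSO (8 equiv), CH2Cl2, −78 to −40 °C; then Et3N, −78 to 0 °C
Reagents that add atoms: none
Why: Direct Swern oxidation of a primary triethylsilyl ether: the chlorosulfonium salt cleaves only the unhindered primary Et3Si ether and oxidises it to the aldehyde, leaving the TBS and TBDPS ethers; cold amine treatment avoids epimerisation at C8.

Step 12
Reactants: 18 (2S,4R)-2-{[tert-butyl(dimethyl)silyl]oxy}-4-({[tert-butyl(diphenyl)silyl]oxy}methyl)hept-6-enal + 19 methyl acrylate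
Product: 20 methyl (3RS,4S,6R)-4-{[tert-butyl(dimethyl)silyl]oxy}-6-({[tert-butyl(diphenyl)silyl]oxy}methyl)-3-hydroxy-2-methylidenenon-8-enoate
Conditions: DABCO (1 equiv), methyl acrylate (10 equiv, neat), r.t., 48 h
Reagents that add atoms: none
Why: Morita–Baylis–Hillman reaction of an activated α-silyloxy aldehyde; the new C7 carbinol is obtained as an epimer mixture, which does not matter because C7 becomes part of an allyl unit in step 14.

**Fragment union and endgame**

Step 13
Reactants: 20 methyl (3RS,4S,6R)-4-{[tert-butyl(dimethyl)silyl]oxy}-6-({[tert-butyl(diphenyl)silyl]oxy}methyl)-3-hydroxy-2-methylidenenon-8-enoate + 9 (2E)-4-{[tert-butyl(diphenyl)silyl]oxy}-3-iodobut-2-enal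
Product: 22 methyl (3RS,4S,6R,10Z)-4-{[tert-butyl(dimethyl)silyl]oxy}-6,10-bis({[tert-butyl(diphenyl)silyl]oxy}methyl)-3-hydroxy-2-methylidene-12-oxododec-10-enoate, via B-alkyl-9-BBN 21 (not isolated)
Conditions: 9-BBN-H (2.4 equiv B–H), THF, 0 °C to r.t.; then aq. Cs2CO3 (quench of excess B–H), 9, PdCl2(dppf) (7 mol %), AsPh3 (14 mol %), DMF, r.t., 3 h
Reagents that add atoms: none
Why: 9-BBN adds only to the monosubstituted terminal alkene (the electron-poor acrylate is much slower and the free OH is held as its borinate), and the primary alkylborane couples with the β-iodoenal with retention of geometry (B-alkyl Suzuki–Miyaura coupling), forming C3–C4.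

Step 14
Reactants: 22 methyl (3RS,4S,6R,10Z)-4-{[tert-butyl(dimethyl)silyl]oxy}-6,10-bis({[tert-butyl(diphenyl)silyl]oxy}methyl)-3-hydroxy-2-methylidene-12-oxododec-10-enoate
Product: 25 (3aS,4S,6R,10Z,11aR)-4-{[tert-butyl(dimethyl)silyl]oxy}-6,10-bis({[tert-butyl(diphenyl)silyl]oxy}methyl)-3-methylidene-3a,4,5,6,7,8,9,11a-octahydrocyclodeca[b]furan-2(3H)-one, via allylindium species 23 (not isolated), via indium alkoxide 24 (not isolated)
Conditions: Pd(PPh3)4 (10 mol %), InI (3 equiv), THF, 40 °C, 22 added by syringe pump over 12 h (final 2 mM); aq. NH4Cl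
Reagents that add atoms: none
Why: Proposed new method: a palladium-catalysed reductive (umpolung) carbonyl allylation run as a ten-membered ring closure directly from the free Morita–Baylis–Hillman alcohol: zerovalent palladium ionises the allylic C7–OH with help from the indium Lewis acid (both C7 epimers give the same 2-(methoxycarbonyl)allyl complex), monovalent indium reduces it to the σ-allylindium 23 bound at C13, and its γ-carbon C7 adds to the C6 aldehyde through a closed six-membered transition state in which both ends of the tether sit equatorial, which should give the anti adduct (6R,7R, H6/H7 trans) with the C8 silyloxy group pseudo-equatorial, after which alkoxide 24 closes the lactone by loss of methoxide; the closest known reactions are the intermolecular palladium/SnCl2 and palladium/InI carbonyl allylations with allylic alcohols and 2-(hydroxymethyl)acrylates, and the CrCl2-mediated Barbier macrocyclisation of 2-(bromomethyl)acrylates to germacranolides. (25 has the same spatial arrangement at C3a as the target; the descriptor reads S only because silicon raises the priority of C4.)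

Step 15
Reactants: 25 (3aS,4S,6R,10Z,11aR)-4-{[tert-butyl(dimethyl)silyl]oxy}-6,10-bis({[tert-butyl(diphenyl)silyl]oxy}methyl)-3-methylidene-3a,4,5,6,7,8,9,11a-octahydrocyclodeca[b]furan-2(3H)-one
Product: 26 (3aR,4S,6R,10Z,11aR)-6,10-bis({[tert-butyl(diphenyl)silyl]oxy}methyl)-4-hydroxy-3-methylidene-3a,4,5,6,7,8,9,11a-octahydrocyclodeca[b]furan-2(3H)-one
Conditions: HF (48 % aq.)/MeCN 1:19, 0 °C to r.t., monitored
Reagents that add atoms: none
Why: Selective acidic desilylation: the secondary TBS ether is cleaved much faster than the two primary TBDPS ethers, and the mild acid does not move the lactone to O8.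

Step 16
Reactants: 26 (3aR,4S,6R,10Z,11aR)-6,10-bis({[tert-butyl(diphenyl)silyl]oxy}methyl)-4-hydroxy-3-methylidene-3a,4,5,6,7,8,9,11a-octahydrocyclodeca[b]furan-2(3H)-one + 27 methacryloyl chloride
Product: 28 (3aR,4S,6R,10Z,11aR)-6,10-bis({[tert-butyl(diphenyl)silyl]oxy}methyl)-3-methylidene-2-oxo-2,3,3a,4,5,6,7,8,9,11a-decahydrocyclodeca[b]furan-4-yl 2-methylprop-2-enoate
Conditions: Et3N (3 equiv), DMAP (0.2 equiv), CH2Cl2, 0 °C
Reagents that add atoms: none
Why: DMAP-catalysed acylation of the only free hydroxyl with an acid chloride, fast enough at 0 °C to outrun translactonisation; configuration at C8 is retained.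

Step 17
Reactants: 28 (3aR,4S,6R,10Z,11aR)-6,10-bis({[tert-butyl(diphenyl)silyl]oxy}methyl)-3-methylidene-2-oxo-2,3,3a,4,5,6,7,8,9,11a-decahydrocyclodeca[b]furan-4-yl 2-methylprop-2-enoate
Product: 29 (3aR,4S,6R,10Z,11aR)-6,10-bis(hydroxymethyl)-3-methylidene-2-oxo-2,3,3a,4,5,6,7,8,9,11a-decahydrocyclodeca[b]furan-4-yl 2-methylprop-2-enoate
Conditions: HF·pyridine (excess), pyridine, THF, 0 °C to r.t., 24 h
Reagents that add atoms: none
Why: Fluoride-mediated desilylation under buffered acidic conditions removes both primary TBDPS ethers without touching the methacrylate or the α-methylene lactone.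

**Compound list**
1 | prop-2-yn-1-ol | C#CCO | starting material
2 | tert-butyl(diphenyl)(prop-2-yn-1-yloxy)silane | C#CCO[Si](c1ccccc1)(c1ccccc1)C(C)(C)C | intermediate
3 | methyl chloroformate | COC(=O)Cl | starting material
4 | lithium acetylide of 2 | [Li]C#CCO[Si](c1ccccc1)(c1ccccc1)C(C)(C)C | intermediate
5 | methyl 4-{[tert-butyl(diphenyl)silyl]oxy}but-2-ynoate | COC(=O)C#CCO[Si](c1ccccc1)(c1ccccc1)C(C)(C)C | intermediate
6 | methyl (2E)-4-{[tert-butyl(diphenyl)silyl]oxy}-3-(trimethylstannyl)but-2-enoate | COC(=O)/C=C(/[Sn](C)(C)C)CO[Si](c1ccccc1)(c1ccccc1)C(C)(C)C | intermediate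
7 | methyl (2E)-4-{[tert-butyl(diphenyl)silyl]oxy}-3-iodobut-2-enoate | COC(=O)/C=C(/I)CO[Si](c1ccccc1)(c1ccccc1)C(C)(C)C | intermediate
8 | (2E)-4-{[tert-butyl(diphenyl)silyl]oxy}-3-iodobut-2-en-1-ol | OC/C=C(/I)CO[Si](c1ccccc1)(c1ccccc1)C(C)(C)C | intermediate
9 | (2E)-4-{[tert-butyl(diphenyl)silyl]oxy}-3-iodobut-2-enal | O=C/C=C(/I)CO[Si](c1ccccc1)(c1ccccc1)C(C)(C)C | intermediate
10 | (5S)-5-(hydroxymethyl)oxolan-2-one | OC[C@@H]1CCC(=O)O1 | starting material
11 | (5S)-5-{[(triethylsilyl)oxy]methyl}oxolan-2-one | CC[Si](CC)(CC)OC[C@@H]1CCC(=O)O1 | intermediate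
12 | allyl bromide (3-bromoprop-1-ene) | C=CCBr | starting material
13 | lithium enolate of 11 | [Li]OC1=CC[C@@H](CO[Si](CC)(CC)CC)O1 | intermediate
14 | (3R,5S)-3-(prop-2-en-1-yl)-5-{[(triethylsilyl)oxy]methyl}oxolan-2-one | O=C1O[C@H](CO[Si](CC)(CC)CC)C[C@H]1CC=C | intermediate
15 | (2S,4R)-4-(hydroxymethyl)-1-[(triethylsilyl)oxy]hept-6-en-2-ol | O[C@H](CO[Si](CC)(CC)CC)C[C@H](CO)CC=C | intermediate
16 | (2S,4R)-4-({[tert-butyl(diphenyl)silyl]oxy}methyl)-1-[(triethylsilyl)oxy]hept-6-en-2-ol | O[C@H](CO[Si](CC)(CC)CC)C[C@H](CO[Si](c1ccccc1)(c1ccccc1)C(C)(C)C)CC=C | intermediate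
17 | (4R,6S)-6-{[tert-butyl(dimethyl)silyl]oxy}-4-({[tert-butyl(diphenyl)silyl]oxy}methyl)-7-[(triethylsilyl)oxy]hept-1-ene | CC(C)(C)[Si](C)(C)O[C@H](CO[Si](CC)(CC)CC)C[C@H](CO[Si](c1ccccc1)(c1ccccc1)C(C)(C)C)CC=C | intermediate
18 | (2S,4R)-2-{[tert-butyl(dimethyl)silyl]oxy}-4-({[tert-butyl(diphenyl)silyl]oxy}methyl)hept-6-enal | CC(C)(C)[Si](C)(C)O[C@H](C=O)C[C@H](CO[Si](c1ccccc1)(c1ccccc1)C(C)(C)C)CC=C | intermediate
19 | methyl acrylate | C=CC(=O)OC | starting material
20 | methyl (3RS,4S,6R)-4-{[tert-butyl(dimethyl)silyl]oxy}-6-({[tert-butyl(diphenyl)silyl]oxy}methyl)-3-hydroxy-2-methylidenenon-8-enoate | CC(C)(C)[Si](C)(C)O[C@H](C(O)C(=C)C(=O)OC)C[C@H](CO[Si](c1ccccc1)(c1ccccc1)C(C)(C)C)CC=C | intermediate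
21 | B-alkyl-9-BBN from 20 (C7 hydroxyl held as its 9-BBN borinate) | CC(C)(C)[Si](C)(C)O[C@H](C(OB1C2CCCC1CCC2)C(=C)C(=O)OC)C[C@H](CO[Si](c1ccccc1)(c1ccccc1)C(C)(C)C)CCCB1C2CCCC1CCC2 | intermediate
22 | methyl (3RS,4S,6R,10Z)-4-{[tert-butyl(dimethyl)silyl]oxy}-6,10-bis({[tert-butyl(diphenyl)silyl]oxy}methyl)-3-hydroxy-2-methylidene-12-oxododec-10-enoate | CC(C)(C)[Si](C)(C)O[C@H](C(O)C(=C)C(=O)OC)C[C@H](CO[Si](c1ccccc1)(c1ccccc1)C(C)(C)C)CCC/C(CO[Si](c1ccccc1)(c1ccccc1)C(C)(C)C)=C/C=O | intermediate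
23 | σ-allylindium (hydroxy)iodide from 22, indium on C13 | CC(C)(C)[Si](C)(C)O[C@H](C=C(C[In](O)I)C(=O)OC)C[C@H](CO[Si](c1ccccc1)(c1ccccc1)C(C)(C)C)CCC/C(CO[Si](c1ccccc1)(c1ccccc1)C(C)(C)C)=C/C=O | intermediate
24 | ring-closed indium alkoxide, methyl 2-[(1R,2R,3Z,8R,10S)-cyclodecenyl]acrylate stage before lactonisation | CC(C)(C)[Si](C)(C)O[C@H]1C[C@H](CO[Si](c2ccccc2)(c2ccccc2)C(C)(C)C)CCC/C(CO[Si](c2ccccc2)(c2ccccc2)C(C)(C)C)=C/[C@@H](O[In](O)I)[C@@H]1C(=C)C(=O)OC | intermediate
25 | (3aS,4S,6R,10Z,11aR)-4-{[tert-butyl(dimethyl)silyl]oxy}-6,10-bis({[tert-butyl(diphenyl)silyl]oxy}methyl)-3-methylidene-3a,4,5,6,7,8,9,11a-octahydrocyclodeca[b]furan-2(3H)-one | CC(C)(C)[Si](C)(C)O[C@H]1C[C@H](CO[Si](c2ccccc2)(c2ccccc2)C(C)(C)C)CCC/C(CO[Si](c2ccccc2)(c2ccccc2)C(C)(C)C)=C/[C@H]2OC(=O)C(=C)[C@H]12 | intermediate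
26 | (3aR,4S,6R,10Z,11aR)-6,10-bis({[tert-butyl(diphenyl)silyl]oxy}methyl)-4-hydroxy-3-methylidene-3a,4,5,6,7,8,9,11a-octahydrocyclodeca[b]furan-2(3H)-one | O[C@H]1C[C@H](CO[Si](c2ccccc2)(c2ccccc2)C(C)(C)C)CCC/C(CO[Si](c2ccccc2)(c2ccccc2)C(C)(C)C)=C/[C@H]2OC(=O)C(=C)[C@H]12 | intermediate
27 | methacryloyl chloride | C=C(C)C(=O)Cl | starting material
28 | (3aR,4S,6R,10Z,11aR)-6,10-bis({[tert-butyl(diphenyl)silyl]oxy}methyl)-3-methylidene-2-oxo-2,3,3a,4,5,6,7,8,9,11a-decahydrocyclodeca[b]furan-4-yl 2-methylprop-2-enoate | C=C(C)C(=O)O[C@H]1C[C@H](CO[Si](c2ccccc2)(c2ccccc2)C(C)(C)C)CCC/C(CO[Si](c2ccccc2)(c2ccccc2)C(C)(C)C)=C/[C@H]2OC(=O)C(=C)[C@H]12 | intermediate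
29 | (3aR,4S,6R,10Z,11aR)-6,10-bis(hydroxymethyl)-3-methylidene-2-oxo-2,3,3a,4,5,6,7,8,9,11a-decahydrocyclodeca[b]furan-4-yl 2-methylprop-2-enoate | C=C(C)C(=O)O[C@H]1C[C@H](CO)CCC/C(CO)=C/[C@H]2OC(=O)C(=C)[C@H]12 | target

**Totals**
Total step count: 17. Longest linear sequence: 11 steps (steps 7–12 then 13–17; the branch through steps 1–6 then 13–17 is also 11).

**Steps most likely to fail**

Step 14 (the proposed new ring closure). Ionisation of the free alcohol may be slow, the 2-(methoxycarbonyl)allyl palladium may lose a β-hydrogen, and the C6/C7 selectivity in the ring is unproven. Fallback with known chemistry, setting out from 22: NBS/Me2S (CH2Cl2, −20 to 0 °C) converts the alcohol with allylic transposition into the Z-allylic bromide F1. Stoichiometric CrCl2 (10 equiv, DMF/THF, 1 mM, r.t.) then performs the established Barbier-type (Nozaki–Hiyama–Kishi) macrocyclisation used for 6,7-trans germacranolides, via the allylchromium dichloride F2 and the ring-closed chromium alkoxide F3, which lactonises and rejoins the route at 25.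

Step 13 (coupling in the presence of an enal, an acrylate and a free hydroxyl). The enal may not survive the basic aqueous coupling, or the TBS group may migrate to the C7 hydroxyl. Fallback, setting out from 20 and the allylic alcohol 8 (one step before 9): the same hydroboration and palladium coupling give the diol F4. MnO2 (CH2Cl2, r.t.) then oxidises only the primary allylic alcohol, because the C7 carbinol next to the ester is far less reactive, and the route is rejoined at 22.

Step 12 (Morita–Baylis–Hillman reaction on a hindered, epimerisable α-silyloxy aldehyde). It may be slow and may erode C8. Fallback, setting out from 18: hydroalumination of methyl propiolate (C#CC(=O)OC) with i-Bu2AlH and N-methylmorpholine N-oxide (THF, 0 °C) gives the vinylalane F5, which adds to 18 at −78 to 0 °C to give the aluminium alkoxide F6; aqueous work-up returns the route at 20 without an amine base.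

**Further compounds**
F1 | step 14 | methyl (2Z,4S,6R,10Z)-2-(bromomethyl)-4-{[tert-butyl(dimethyl)silyl]oxy}-6,10-bis({[tert-butyl(diphenyl)silyl]oxy}methyl)-12-oxododeca-2,10-dienoate | CC(C)(C)[Si](C)(C)O[C@H](/C=C(\CBr)C(=O)OC)C[C@H](CO[Si](c1ccccc1)(c1ccccc1)C(C)(C)C)CCC/C(CO[Si](c1ccccc1)(c1ccccc1)C(C)(C)C)=C/C=O
F2 | step 14 | allylchromium dichloride from F1, chromium on C13 | CC(C)(C)[Si](C)(C)O[C@H](C=C(C[Cr](Cl)Cl)C(=O)OC)C[C@H](CO[Si](c1ccccc1)(c1ccccc1)C(C)(C)C)CCC/C(CO[Si](c1ccccc1)(c1ccccc1)C(C)(C)C)=C/C=O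
F3 | step 14 | ring-closed chromium alkoxide before lactonisation | CC(C)(C)[Si](C)(C)O[C@H]1C[C@H](CO[Si](c2ccccc2)(c2ccccc2)C(C)(C)C)CCC/C(CO[Si](c2ccccc2)(c2ccccc2)C(C)(C)C)=C/[C@@H](O[Cr](Cl)Cl)[C@@H]1C(=C)C(=O)OC
F4 | step 13 | methyl (3RS,4S,6R,10Z)-4-{[tert-butyl(dimethyl)silyl]oxy}-6,10-bis({[tert-butyl(diphenyl)silyl]oxy}methyl)-3,12-dihydroxy-2-methylidenedodec-10-enoate | CC(C)(C)[Si](C)(C)O[C@H](C(O)C(=C)C(=O)OC)C[C@H](CO[Si](c1ccccc1)(c1ccccc1)C(C)(C)C)CCC/C(CO[Si](c1ccccc1)(c1ccccc1)C(C)(C)C)=C/CO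
F5 | step 12 | methyl 2-[bis(2-methylpropyl)alumanyl]prop-2-enoate | C=C([Al](CC(C)C)CC(C)C)C(=O)OC
F6 | step 12 | diisobutylaluminium alkoxide of 20 | CC(C)(C)[Si](C)(C)O[C@H](C(O[Al](CC(C)C)CC(C)C)C(=C)C(=O)OC)C[C@H](CO[Si](c1ccccc1)(c1ccccc1)C(C)(C)C)CC=C
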